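**Plan**
- Numbering: ring carbons C1 (tertiary carbinol bearing acyl C2), C5 (CH–O-isovalerate), C6 (lactone O–CH), C7 (bearing C11; C12 lactone C=O, C13 =CH2), C8, C9 (CHOH), C10 (CHMe); C3=C4 is the Z alkene; α is the face of the C6 oxygen, β the other.
- Retrosynthesis cuts C2–C3 (propenyl anion onto a C2 aldehyde), the lactone C12–O bond and C11=C13, the C5 ester and the C1, C5 and C9 oxygens (back to a C1=C5 enoate and a C8=C9 enol silane), and last C1–C10 and C6–C7 of the carbocycle.
- What makes this possible: the cycloheptane is a three-carbon unit C1–C5–C6 carrying the C2 carbonyl joined to a four-carbon unit C7–C10, with the C6 oxygen, C7 chain and C10 methyl all α. This is the pattern left by a vinylcarbenoid adding to a diene through cyclopropanation and Cope rearrangement.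
- Forward: the vinyldiazoacetate and the dienol silane are made separately, the seven-membered ring forms in one operation, the ring oxygens and side arms are then adjusted, and the γ-lactone closes in the final step.
- Stereochemistry: C10 from the chiral rhodium carboxylate, C6 and C7 from the boat Cope, C1 and C5 from β-face directed epoxidation then anti opening at C1, C9 from C1-hydroxyl-directed hydride delivery, the Z alkene from (Z)-propenyllithium.

Key step: step 6

Assumption: the approach of 9 to the Rh2(DOSP)4 carbenoid is taken from the accepted model for styrene cyclopropanation, with C9 in the benzylic position and the C10 methyl beside the carbenoid vinyl group; the route is written for the catalyst enantiomer that leads to the drawn configuration of 12.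

**Route**

Step 1
Reactants: 1 (tert-butyldimethylsilyloxy)acetaldehyde; 2 methyl diazoacetate
Product: 3 methyl 4-(tert-butyldimethylsilyloxy)-2-diazo-3-hydroxybutanoate (racemic)
Conditions: DBU (10 mol%), MeCN, 0 °C to rt
Reagents that add atoms: none
Why: Base-catalysed aldol-type addition of the diazoacetate carbon to an aldehyde is a standard entry to β-hydroxy α-diazo esters, and the new carbinol centre is removed in the next step.

Step 2
Reactants: 3
Product: 4 methyl (E)-4-(tert-butyldimethylsilyloxy)-2-diazobut-3-enoate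
Conditions: POCl3, Et3N, CH2Cl2, 0 °C; kept cold and used at once
Reagents that add atoms: none
Why: Dehydration (elimination) of β-hydroxy α-diazo esters with POCl3/Et3N is the usual route to vinyldiazoacetates and should give the conjugated E enol ether, with the silyloxy group trans to the diazo ester.

Step 3
Reactants: 5 3-(4-methoxybenzyloxy)propan-1-ol
Product: 6 3-(4-methoxybenzyloxy)propanal
Conditions: Dess–Martin periodinane, NaHCO3, CH2Cl2, 0 °C to rt
Reagents that add atoms: none
Why: Buffered Dess–Martin oxidation stops at the aldehyde and avoids β-elimination of the ether.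

Step 4
Reactants: 6; 7 dimethyl (2-oxobutyl)phosphonate
Product: 8 (E)-7-(4-methoxybenzyloxy)hept-4-en-3-one
Conditions: LiCl, i-Pr2NEt, MeCN, rt
Reagents that add atoms: none
Why: Horner–Wadsworth–Emmons olefination under mild LiCl/amine conditions gives the E enone and spares the base-sensitive β-alkoxy aldehyde.

Step 5
Reactants: 8
Product: 9 tert-butyl{[(2Z,4E)-7-(4-methoxybenzyloxy)hepta-2,4-dien-3-yl]oxy}dimethylsilane
Conditions: KN(SiMe3)2, THF, −78 °C; then TBSCl, −78 to 0 °C
Reagents that add atoms: tert-butyldimethylsilyl chloride, CC(C)(C)[Si](C)(C)Cl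
Why: Kinetic deprotonation of the enone at the α′ methylene by a hindered potassium amide gives the cross-conjugated Z(O) enolate, and O-silylation (silyl enol ether formation) fixes the 2Z geometry beside the 4E alkene.

Step 6
Reactants: 4; 9
Product: 12 methyl 3,6-bis(tert-butyldimethylsilyloxy)-4-[2-(4-methoxybenzyloxy)ethyl]-7-methylcyclohepta-1,5-diene-1-carboxylate (C1=C5 enoate; C8=C9 enol silane; C6 OTBS/C7 chain/C10 methyl all α), via trans-dialkenylcyclopropane 10 (not isolated), via cis-divinylcyclopropane 11 (not isolated)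
Conditions: Rh2(DOSP)4 [dirhodium tetrakis(N-(4-dodecylbenzenesulfonyl)prolinate)] (2 mol%, the enantiomer that gives 12 as drawn), hexanes, −40 °C to rt, slow addition of 4 (1.5 equiv); then 50 °C
Reagents that add atoms: none
Why: The catalyst converts 4 into a vinylcarbenoid of divalent rhodium that cyclopropanates the electron-rich C9=C10 enol-silane alkene of 9 (C10 bonding first), and a [3,3] Cope shift of the derived cis-divinylcyclopropane then breaks C1–C9 and joins C6 to C7; the closest known reaction is the tandem cyclopropanation/Cope rearrangement (formal (4+3) cycloaddition) of vinyldiazoacetates with dienes. The seven-membered ring closes in the sigmatropic step through a boat transition state, as a ring expansion of the cyclopropane and not by an end-to-end cyclisation. C10 is set in the cyclopropanation by the chiral prolinate ligands, which choose the face of the enol silane, the Z geometry keeping the methyl cis to the silyloxy group and trans to the C8 vinyl. Because the carbenoid places the substituted alkene terminus (methyl, silyloxy) beside its own vinyl group, the first cyclopropane 10 is expected to be the trans-dialkenyl isomer; its C1–C9 bond carries vicinal silyloxy donor and ester acceptor groups and should ionise reversibly, so that C1 epimerises to 11, the only isomer with a low-lying boat (methyl anti to both alkenyl groups), which is drained by the Cope shift. In that boat the E siloxyvinyl terminus and the E C7=C8 alkene put the C6 silyloxy group and the C7 side chain on the face of the C10 methyl, which sets C6 and C7. The step also needs site selectivity for the enol-silane alkene over C7=C8, secured because such donor/acceptor carbenoids attack electron-rich alkenes and do not react with trans-1,2-disubstituted ones, and the non-polar solvent is chosen to keep the ion pair from collapsing to a cyclopentene.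

Step 7
Reactants: 12
Product: 13 the C2 primary allylic alcohol (CO2Me of 12 reduced to CH2OH)
Conditions: i-Bu2AlH, CH2Cl2, −78 °C; aq. potassium sodium tartrate work-up
Reagents that add atoms: none
Why: 1,2-Reduction of the enoate by i-Bu2AlH gives the allylic alcohol and leaves the silyl enol ether, the silyl ether and the PMB ether untouched.

Step 8
Reactants: 13
Product: 14 the 2,3-epoxy alcohol (β-epoxide across C1–C5; CH2OH α at C1)
Conditions: VO(acac)2 (5 mol%), t-BuOOH (in decane), CH2Cl2, 0 °C
Reagents that add atoms: tert-butyl hydroperoxide, CC(C)(C)OO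
Why: Vanadium-catalysed hydroxyl-directed epoxidation acts only on the C1=C5 alkene of the allylic alcohol, and the exocyclic CH2OH delivers oxygen to the open β face, opposite the α C6 silyloxy and C10 methyl groups, which sets C1 and C5.

Step 9
Reactants: 14
Product: 16 the triol ketone (C9 ketone; C1 OH α; C2H2OH β; C5 OH β), via epoxy ketone 15 (not isolated)
Conditions: HClO4 (0.1 M aq.), THF, 0 °C to rt
Reagents that add atoms: water, O
Why: Acid-catalysed epoxide hydrolysis: after fast hydrolysis of the silyl enol ether, water opens the protonated epoxide at the tertiary carbon C1 with inversion (anti opening), so the C1 hydroxyl becomes α, the hydroxymethyl β, and the C5 hydroxyl stays β.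

Step 10
Reactants: 16
Product: 17 the C2 O-triethylsilyl ether of 16
Conditions: Et3SiCl (1.05 equiv), imidazole, CH2Cl2, −20 °C
Reagents that add atoms: chlorotriethylsilane, CC[Si](CC)(CC)Cl
Why: Silylation at low temperature selects the primary C2 hydroxyl over the hindered secondary C5 and tertiary C1 hydroxyls.

Step 11
Reactants: 17
Product: 18 the C5 isovalerate (3-methylbutanoate) of 17
Conditions: isovaleric anhydride, DMAP, Et3N, CH2Cl2, 0 °C to rt
Reagents that add atoms: isovaleric anhydride, CC(C)CC(=O)OC(=O)CC(C)C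
Why: DMAP-catalysed acylation esterifies the only acylable hydroxyl left, the secondary C5–OH, while the tertiary C1–OH does not react.

Step 12
Reactants: 18
Product: 19 the C9 β-alcohol (1,3-anti to the C1 hydroxyl, trans to the C10 methyl)
Conditions: Me4NBH(OAc)3, MeCN/AcOH (1:1), −30 °C
Reagents that add atoms: none
Why: Evans–Saksena reduction: the C1 hydroxyl binds boron and delivers hydride intramolecularly to the α face of the C9 ketone through a six-membered transition state, which sets C9 with the hydroxyl β.

Step 13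
Reactants: 19
Product: 20 the C9 O-TBS ether of 19
Conditions: TBSOTf (1.2 equiv), 2,6-lutidine, CH2Cl2, −78 °C
Reagents that add atoms: tert-butyldimethylsilyl trifluoromethanesulfonate, CC(C)(C)[Si](C)(C)OS(=O)(=O)C(F)(F)F
Why: Silyl triflate silylation at −78 °C protects the secondary C9 hydroxyl ahead of the tertiary C1 hydroxyl, so later oxidations cannot touch C9.

Step 14
Reactants: 20
Product: 21 the C12 primary alcohol (PMB removed)
Conditions: DDQ, CH2Cl2/pH 7 buffer, 0 °C
Reagents that add atoms: none
Why: Oxidative cleavage of the PMB ether by DDQ frees the C12 hydroxyl without affecting the silyl ethers or the ester.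

Step 15
Reactants: 21
Product: 22 the C12 aldehyde
Conditions: Dess–Martin periodinane, NaHCO3, CH2Cl2, 0 °C to rt
Reagents that add atoms: none
Why: Dess–Martin oxidation takes the primary alcohol to the aldehyde, the tertiary hydroxyl being inert.

Step 16
Reactants: 22
Product: 23 the α-methylene aldehyde (C11=C13H2, C12 CHO)
Conditions: aq. CH2O (37%), pyrrolidine (10 mol%), propionic acid (10 mol%), i-PrOH, 45 °C
Reagents that add atoms: formaldehyde, C=O
Why: Amine-catalysed α-methylenation (Mannich condensation then elimination) acts only on the enolisable C12 aldehyde and installs C13 without strong base.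

Step 17
Reactants: 23
Product: 24 the 2-substituted acrylic acid (C12 CO2H)
Conditions: NaClO2, NaH2PO4, 2-methylbut-2-ene, t-BuOH/H2O, 0 °C to rt
Reagents that add atoms: sodium chlorite, [Na+].[O-]Cl=O
Why: Pinnick oxidation converts the enal into the acid chemoselectively, the alkene scavenger removing hypochlorous acid.

Step 18
Reactants: 24
Product: 25 the C2 primary alcohol (triethylsilyl group removed)
Conditions: PPTS (cat.), MeOH/CH2Cl2, 0 °C
Reagents that add atoms: none
Why: Acid-catalysed methanolysis cleaves the primary triethylsilyl ether far faster than the two secondary TBS ethers.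

Step 19
Reactants: 25
Product: 26 the C2 aldehyde (α-hydroxy aldehyde)
Conditions: Dess–Martin periodinane, NaHCO3, CH2Cl2, 0 °C
Reagents that add atoms: none
Why: Dess–Martin oxidation of the primary alcohol of the primary/tertiary 1,2-diol gives the α-hydroxy aldehyde, which has no α-hydrogen and cannot epimerise.

Step 20
Reactants: 26
Product: 27 the C2 carbinol bearing the (Z)-prop-1-enyl group (both C2 epimers)
Conditions: (Z)-prop-1-enyllithium (3.3 equiv; from (Z)-1-bromoprop-1-ene and t-BuLi, Et2O, −78 °C), THF, −78 °C; NH4Cl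
Reagents that add atoms: (Z)-1-bromoprop-1-ene, C/C=C\Br
Why: 1,2-Addition of an alkenyllithium made by bromine–lithium exchange with retention of geometry brings in C3, C4 and the methyl as the Z alkene; the first two equivalents deprotonate the acid and the C1 hydroxyl, the carboxylate is inert, and the C2 configuration is irrelevant since C2 is oxidised next.

Step 21
Reactants: 27
Product: 28 the Z enone (C2 ketone)
Conditions: Dess–Martin periodinane, NaHCO3, CH2Cl2, 0 °C
Reagents that add atoms: none
Why: Dess–Martin oxidation of the allylic alcohol gives the enone under buffered, non-nucleophilic conditions that should not isomerise the Z alkene.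

Step 22
Reactants: 28
Product: 30 CNP0186412.2, via dihydroxy acid 29 (not isolated)
Conditions: aq. HF (48%), MeCN, 0 °C to rt
Reagents that add atoms: none
Why: Acidic fluoride desilylation frees the C6 and C9 hydroxyls, and the cis γ-hydroxy acrylic acid closes by acid-catalysed lactonisation (5-exo-trig acyl substitution) to the α-methylene γ-butyrolactone, conditions the Z enone and isovalerate should survive.

**Compound list**

1 | (tert-butyldimethylsilyloxy)acetaldehyde | O=CCO[Si](C)(C)C(C)(C)C | starting material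
2 | methyl diazoacetate | COC(=O)C=[N+]=[N-] | starting material
3 | methyl 4-(tert-butyldimethylsilyloxy)-2-diazo-3-hydroxybutanoate (racemic) | COC(=O)C(=[N+]=[N-])C(O)CO[Si](C)(C)C(C)(C)C | intermediate
4 | methyl (E)-4-(tert-butyldimethylsilyloxy)-2-diazobut-3-enoate | COC(=O)C(=[N+]=[N-])/C=C/O[Si](C)(C)C(C)(C)C | intermediate
5 | 3-(4-methoxybenzyloxy)propan-1-ol | OCCCOCc1ccc(OC)cc1 | starting material
6 | 3-(4-methoxybenzyloxy)propanal | O=CCCOCc1ccc(OC)cc1 | intermediate
7 | dimethyl (2-oxobutyl)phosphonate | CCC(=O)CP(=O)(OC)OC | starting material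
8 | (E)-7-(4-methoxybenzyloxy)hept-4-en-3-one | CCC(=O)/C=C/CCOCc1ccc(OC)cc1 | intermediate
9 | tert-butyl{[(2Z,4E)-7-(4-methoxybenzyloxy)hepta-2,4-dien-3-yl]oxy}dimethylsilane | C/C=C(O[Si](C)(C)C(C)(C)C)/C=C/CCOCc1ccc(OC)cc1 | intermediate
10 | first-formed cyclopropane (C1, C9, C10), alkenyl groups trans, methyl and C9 silyloxy cis to the siloxyvinyl group (not isolated) | COC(=O)[C@]1(/C=C/O[Si](C)(C)C(C)(C)C)[C@@H](C)[C@]1(O[Si](C)(C)C(C)(C)C)/C=C/CCOCc1ccc(OC)cc1 | intermediate
11 | C1 epimer of 10: cis-divinylcyclopropane, methyl anti to both alkenyl groups (not isolated) | COC(=O)[C@@]1(/C=C/O[Si](C)(C)C(C)(C)C)[C@@H](C)[C@]1(O[Si](C)(C)C(C)(C)C)/C=C/CCOCc1ccc(OC)cc1 | intermediate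
12 | methyl 3,6-bis(tert-butyldimethylsilyloxy)-4-[2-(4-methoxybenzyloxy)ethyl]-7-methylcyclohepta-1,5-diene-1-carboxylate; C6 OTBS, C7 chain, C10 methyl all α | CC(C)(C)[Si](C)(C)O[C@@H]1[C@H](CCOCc2ccc(OC)cc2)C=C(O[Si](C)(C)C(C)(C)C)[C@H](C)C(C(=O)OC)=C1 | intermediate
13 | C2 allylic alcohol from 12 | CC(C)(C)[Si](C)(C)O[C@@H]1[C@H](CCOCc2ccc(OC)cc2)C=C(O[Si](C)(C)C(C)(C)C)[C@H](C)C(CO)=C1 | intermediate
14 | C1–C5 β-epoxide of 13 (CH2OH α at C1) | CC(C)(C)[Si](C)(C)O[C@@H]1[C@H](CCOCc2ccc(OC)cc2)C=C(O[Si](C)(C)C(C)(C)C)[C@H](C)[C@@]2(CO)O[C@@H]12 | intermediate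
15 | epoxy ketone: 14 with the enol silane hydrolysed to the C9 ketone (not isolated) | CC(C)(C)[Si](C)(C)O[C@@H]1[C@H](CCOCc2ccc(OC)cc2)CC(=O)[C@H](C)[C@@]2(CO)O[C@@H]12 | intermediate
16 | triol ketone: C9 ketone, C1 OH α, C2H2OH β, C5 OH β, C6 OTBS α, C7 CH2CH2OPMB α, C10 methyl α | CC(C)(C)[Si](C)(C)O[C@@H]1[C@H](CCOCc2ccc(OC)cc2)CC(=O)[C@H](C)[C@@](O)(CO)[C@H]1O | intermediate
17 | 16 with C2–O-SiEt3 | CC(C)(C)[Si](C)(C)O[C@@H]1[C@H](CCOCc2ccc(OC)cc2)CC(=O)[C@H](C)[C@@](O)(CO[Si](CC)(CC)CC)[C@H]1O | intermediate
18 | 17 with C5 O-isovalerate | CC(C)(C)[Si](C)(C)O[C@@H]1[C@H](CCOCc2ccc(OC)cc2)CC(=O)[C@H](C)[C@@](O)(CO[Si](CC)(CC)CC)[C@H]1OC(=O)CC(C)C | intermediate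
19 | 18 with C9 reduced to the β-alcohol | CC(C)(C)[Si](C)(C)O[C@@H]1[C@H](CCOCc2ccc(OC)cc2)C[C@@H](O)[C@H](C)[C@@](O)(CO[Si](CC)(CC)CC)[C@H]1OC(=O)CC(C)C | intermediate
20 | 19 with C9 OTBS | CC(C)(C)[Si](C)(C)O[C@@H]1[C@H](CCOCc2ccc(OC)cc2)C[C@@H](O[Si](C)(C)C(C)(C)C)[C@H](C)[C@@](O)(CO[Si](CC)(CC)CC)[C@H]1OC(=O)CC(C)C | intermediate
21 | 20 with the C12 hydroxyl free | CC(C)(C)[Si](C)(C)O[C@@H]1[C@H](CCO)C[C@@H](O[Si](C)(C)C(C)(C)C)[C@H](C)[C@@](O)(CO[Si](CC)(CC)CC)[C@H]1OC(=O)CC(C)C | intermediate
22 | C12 aldehyde | CC(C)(C)[Si](C)(C)O[C@@H]1[C@H](CC=O)C[C@@H](O[Si](C)(C)C(C)(C)C)[C@H](C)[C@@](O)(CO[Si](CC)(CC)CC)[C@H]1OC(=O)CC(C)C | intermediate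
23 | α-methylene aldehyde (C11=C13H2) | CC(C)(C)[Si](C)(C)O[C@@H]1[C@H](C(=C)C=O)C[C@@H](O[Si](C)(C)C(C)(C)C)[C@H](C)[C@@](O)(CO[Si](CC)(CC)CC)[C@H]1OC(=O)CC(C)C | intermediate
24 | acrylic acid (C12 CO2H) | CC(C)(C)[Si](C)(C)O[C@@H]1[C@H](C(=C)C(=O)O)C[C@@H](O[Si](C)(C)C(C)(C)C)[C@H](C)[C@@](O)(CO[Si](CC)(CC)CC)[C@H]1OC(=O)CC(C)C | intermediate
25 | 24 with the C2 hydroxyl free | CC(C)(C)[Si](C)(C)O[C@@H]1[C@H](C(=C)C(=O)O)C[C@@H](O[Si](C)(C)C(C)(C)C)[C@H](C)[C@@](O)(CO)[C@H]1OC(=O)CC(C)C | intermediate
26 | C2 aldehyde | CC(C)(C)[Si](C)(C)O[C@@H]1[C@H](C(=C)C(=O)O)C[C@@H](O[Si](C)(C)C(C)(C)C)[C@H](C)[C@@](O)(C=O)[C@H]1OC(=O)CC(C)C | intermediate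
27 | C2 (Z)-prop-1-enyl carbinol (C2 epimers) | CC(C)(C)[Si](C)(C)O[C@@H]1[C@H](C(=C)C(=O)O)C[C@@H](O[Si](C)(C)C(C)(C)C)[C@H](C)[C@@](O)(C(O)/C=C\C)[C@H]1OC(=O)CC(C)C | intermediate
28 | Z enone acid, C6 and C9 still OTBS | CC(C)(C)[Si](C)(C)O[C@@H]1[C@H](C(=C)C(=O)O)C[C@@H](O[Si](C)(C)C(C)(C)C)[C@H](C)[C@@](O)(C(=O)/C=C\C)[C@H]1OC(=O)CC(C)C | intermediate
29 | dihydroxy acid: 28 without the two TBS groups (not isolated) | O[C@@H]1[C@H](C(=C)C(=O)O)C[C@@H](O)[C@H](C)[C@@](O)(C(=O)/C=C\C)[C@H]1OC(=O)CC(C)C | intermediate
30 | CNP0186412.2; (1S,5S,6R,7S,9R,10S) in the numbering used here; α-methylene γ-lactone cis-fused at C6/C7 | C=C1C(=O)O[C@@H]2[C@H]1C[C@@H](O)[C@H](C)[C@@](O)(C(=O)/C=C\C)[C@H]2OC(=O)CC(C)C | target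

**Count and risks**

Total steps: 22. Longest linear sequence: 20 (steps 3 to 22, from 5).

Step 6. The bulky chiral carboxylate may capture the carbenoid too slowly at the hindered trisubstituted enol-silane alkene, so that carbene dimerisation or cyclisation of 4 to a pyrazole takes over. It may also show poor facial selectivity, or the ion pair from the donor–acceptor cyclopropane may collapse to a cyclopentene. Fallback: move stereocontrol from the catalyst to an ester auxiliary and use a small achiral catalyst. Pantolactone (whichever enantiomer matches the required face) is acylated with bromoacetyl bromide to pantolactonyl bromoacetate F1, and N,N′-ditosylhydrazine with DBU converts it into pantolactonyl diazoacetate F2. Setting out from aldehyde 1, F2 takes the place of 2 in the chemistry of steps 1 and 2 to give the hydroxy diazo ester F3 and then the auxiliary-bearing vinyldiazoacetate F4. Rh2(O2CC7H15)4 effects the same cyclopropanation/Cope sequence with 9 to give the pantolactonyl cycloheptadiene ester F5, and the i-Bu2AlH reduction of step 7 cleaves the auxiliary and returns to the route at 13.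

Step 9. The ring opening may lose regiocontrol (water attacking C5, or the freshly unmasked C9 ketone taking part), the β-hydroxy ketone may dehydrate, or the C6 silyl ether may be lost under the acid. Fallback: deliver the C1 oxygen intramolecularly. From 14, Boc2O/DMAP gives the C2 tert-butyl carbonate F6. BF3·OEt2 in CH2Cl2 at −78 °C lets the carbonate carbonyl oxygen open the epoxide at C1 in a 5-exo mode with inversion and loss of isobutene, giving the spiro cyclic carbonate F7 with the C5 hydroxyl β and the enol silane intact. K2CO3 in MeOH followed by a brief dilute-acid work-up removes the carbonate and the enol silane and returns to the route at 16.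

Step 20. The alkenyllithium may attack the isovalerate, act only as a base on the polyanion, or lose part of its Z geometry during formation. Fallback: set the Z alkene by alkyne semi-reduction instead. From 26, CH3C≡CMgBr (THF, −78 to 0 °C), which does not attack esters under these conditions, gives the propargylic alcohol F8. Hydrogenation over Pd/CaCO3 poisoned with Pb(OAc)2 in the presence of quinoline then gives the Z alkene and returns to the route at 27.

**Further compounds**

F1 | step 6 | 4,4-dimethyl-2-oxooxolan-3-yl 2-bromoacetate (one enantiomer; the SMILES of F1–F5 omit the configuration of the pantolactone stereocentre) | CC1(C)COC(=O)C1OC(=O)CBr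
F2 | step 6 | 4,4-dimethyl-2-oxooxolan-3-yl 2-diazoacetate | CC1(C)COC(=O)C1OC(=O)C=[N+]=[N-]
F3 | step 6 | 4,4-dimethyl-2-oxooxolan-3-yl 4-(tert-butyldimethylsilyloxy)-2-diazo-3-hydroxybutanoate | CC1(C)COC(=O)C1OC(=O)C(=[N+]=[N-])C(O)CO[Si](C)(C)C(C)(C)C
F4 | step 6 | 4,4-dimethyl-2-oxooxolan-3-yl (E)-4-(tert-butyldimethylsilyloxy)-2-diazobut-3-enoate | CC1(C)COC(=O)C1OC(=O)C(=[N+]=[N-])/C=C/O[Si](C)(C)C(C)(C)C
F5 | step 6 | pantolactonyl ester analogue of 12 | CC(C)(C)[Si](C)(C)O[C@@H]1[C@H](CCOCc2ccc(OC)cc2)C=C(O[Si](C)(C)C(C)(C)C)[C@H](C)C(C(=O)OC2C(=O)OCC2(C)C)=C1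
F6 | step 9 | C2 tert-butyl carbonate of 14 | CC(C)(C)[Si](C)(C)O[C@@H]1[C@H](CCOCc2ccc(OC)cc2)C=C(O[Si](C)(C)C(C)(C)C)[C@H](C)[C@@]2(COC(=O)OC(C)(C)C)O[C@@H]12
F7 | step 9 | C1/C2 cyclic carbonate with free β C5 hydroxyl and intact enol silane | CC(C)(C)[Si](C)(C)O[C@@H]1[C@H](CCOCc2ccc(OC)cc2)C=C(O[Si](C)(C)C(C)(C)C)[C@H](C)[C@@](O3)(COC3=O)[C@H]1O
F8 | step 20 | C2 prop-1-ynyl carbinol (C2 epimers) | CC(C)(C)[Si](C)(C)O[C@@H]1[C@H](C(=C)C(=O)O)C[C@@H](O[Si](C)(C)C(C)(C)C)[C@H](C)[C@@](O)(C(O)C#CC)[C@H]1OC(=O)CC(C)C
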